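**Plan**

- Cuts, in retrosynthetic order: the C6–O ester bond (aryl acid 21), the pyran O2–C3 bond (alkyne hydroalkoxylation), the C8a–C1 bond (hydroxymethyl by Stille coupling) and the C4a–C4 bond (conjugate alkynylation), which leads back to the cyclohexenone 14.
- Enabling feature: C7 carries CH3 and OH next to the C8 ketone inside the carbocycle C4a–C5–C6–C7–C8–C8a. Such a 2-hydroxy-2-methylcyclohexenone is the ring-enlarged, more stable isomer of a 1-acetylcyclopent-2-en-1-ol, so the C6–C7 bond is cut and C6 is re-attached to C8 (cyclopentenol 13).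
- 13 is cut at its ring alkene (metathesis) and at the carbinol–acetyl bond (acetyl anion addition to dienone 8, made from (S)-glycidyl trityl ether and two vinyl Grignard additions).
- Forward order: cyclopentene by RCM, cyclohexenone by ring expansion, C6 ester, alkyne at C4a, CH2OH at C8a, pyran ring last by 6-endo closure, then desilylation.
- Stereochemistry: C6 comes from the epoxide; the carbinol is set by chelation-controlled addition and its chirality is passed to C7 in the chelated 1,2-shift; the E propenyl group comes from (E)-crotonaldehyde.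

Key step: step 9

Abbreviations in names: PMB = 4-methoxybenzyl, Tr = triphenylmethyl, TBS = tert-butyldimethylsilyl, TES = triethylsilyl, TMS = trimethylsilyl, Piv = pivaloyl, DMP = Dess–Martin periodinane.

Assumption: the target is taken exactly as the SMILES is written, i.e. (6S,7S) with the C6 acyloxy group and the C7 hydroxyl cis on the carbocycle and an E propenyl group.

**Route**

Step 1
Reactants: 1 (S)-glycidyl trityl ether; 2 vinylmagnesium bromide
Product: 3 (2S)-1-(trityloxy)pent-4-en-2-ol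
Conditions: 2 (1.5 equiv), CuI (10 mol %), THF, −40 → −20 °C; aq. NH4Cl
Reagents that add atoms: none
Why: Copper-catalysed Grignard opening of a terminal epoxide at its unsubstituted carbon (SN2) is a standard route to homoallylic alcohols and leaves the stereocentre of 1 untouched, so the C6 configuration of the target is fixed here.

Step 2
Reactants: 3 (2S)-1-(trityloxy)pent-4-en-2-ol
Product: 4 (2S)-2-(PMB-oxy)-1-(trityloxy)pent-4-ene
Conditions: NaH, PMBCl, Bu4NI (cat.), DMF, 0 °C → rt
Reagents that add atoms: 4-methoxybenzyl chloride, COc1ccc(CCl)cc1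
Why: Williamson etherification of the secondary alkoxide is routine, and the PMB ether is chosen because it chelates well in step 7 and can be removed oxidatively in step 10.

Step 3
Reactants: 4 (2S)-2-(PMB-oxy)-1-(trityloxy)pent-4-ene
Product: 5 (2S)-2-(PMB-oxy)pent-4-en-1-ol
Conditions: p-TsOH·H2O (10 mol %), MeOH/CH2Cl2 (1:1), rt
Reagents that add atoms: none
Why: Acid-catalysed methanolysis cleaves the trityl ether through the trityl cation much faster than the secondary PMB ether, so the primary alcohol should be freed selectively.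

Step 4
Reactants: 5 (2S)-2-(PMB-oxy)pent-4-en-1-ol
Product: 6 (2S)-2-(PMB-oxy)pent-4-enal
Conditions: DMP, NaHCO3, CH2Cl2, 0 °C → rt; used crude
Reagents that add atoms: none
Why: Dess–Martin oxidation under bicarbonate buffering should give the α-alkoxy aldehyde without epimerisation when it is used at once.

Step 5
Reactants: 6 (2S)-2-(PMB-oxy)pent-4-enal; 2 vinylmagnesium bromide
Product: 7 (4S)-4-(PMB-oxy)hepta-1,6-dien-3-ol (both C3 epimers)
Conditions: 2 (1.3 equiv), THF, −78 °C; aq. NH4Cl
Reagents that add atoms: none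
Why: 1,2-Addition of a vinyl Grignard reagent to the aldehyde gives the allylic alcohol, and the configuration of the new carbinol does not matter because it is oxidised in step 6.

Step 6
Reactants: 7 (4S)-4-(PMB-oxy)hepta-1,6-dien-3-ol
Product: 8 (4S)-4-(PMB-oxy)hepta-1,6-dien-3-one
Conditions: DMP, NaHCO3, CH2Cl2, 0 °C; used at once
Reagents that add atoms: none
Why: Dess–Martin oxidation of the allylic alcohol gives the vinyl ketone under neutral conditions that should leave the α-stereocentre and both alkenes intact.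

Step 7
Reactants: 8 (4S)-4-(PMB-oxy)hepta-1,6-dien-3-one; 9 ethyl vinyl ether
Product: 12 (3R,4S)-3-ethenyl-3-hydroxy-4-(PMB-oxy)hept-6-en-2-one, via 1-ethoxyvinyllithium 10 (not isolated), via enol ether adduct 11 (not isolated)
Conditions: 9 (slight excess), t-BuLi, THF, −78 → 0 °C; then 8 premixed with MgBr2·OEt2, CH2Cl2, −78 °C; then 1 M HCl, THF, 0 °C
Reagents that add atoms: water, O
Why: 1-Ethoxyvinyllithium, a masked acetyl anion, adds 1,2 to the ketone held in a five-membered magnesium chelate with the PMB ether oxygen (Cram chelate model) from the face of the α-hydrogen, which places the new hydroxyl cis to OPMB once the vinyl and allyl arms are joined in a ring, and brief aqueous acid then hydrolyses the enol ether to the methyl ketone.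

Step 8
Reactants: 12 (3R,4S)-3-ethenyl-3-hydroxy-4-(PMB-oxy)hept-6-en-2-one
Product: 13 1-[(1R,5S)-1-hydroxy-5-(PMB-oxy)cyclopent-2-en-1-yl]ethanone
Conditions: Grubbs second-generation catalyst (3 mol %), CH2Cl2, 40 °C
Reagents that add atoms: none
Why: Ring-closing metathesis of the 1,6-diene closes the cyclopentene with loss of ethylene, and a free tertiary allylic alcohol is tolerated by the ruthenium catalyst.

Step 9
Reactants: 13 1-[(1R,5S)-1-hydroxy-5-(PMB-oxy)cyclopent-2-en-1-yl]ethanone
Product: 14 (5S,6S)-6-hydroxy-5-(PMB-oxy)-6-methylcyclohex-2-en-1-one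
Conditions: Al(OtBu)3 (2 equiv), toluene, 80 °C; aq. Rochelle salt
Reagents that add atoms: none
Why: Exchange of a tert-butoxide ligand for the tertiary hydroxyl puts aluminium on the carbinol oxygen of 13, and coordination of the acetyl oxygen gives a five-membered syn chelate in which the ring carbon C5 shifts with its bonding pair from the carbinol carbon to the acetyl carbon while the carbinol collapses to the ring ketone. This is the Lewis-acid-mediated α-ketol (acyloin) rearrangement known for the ring enlargement of 1-acylcycloalkanols, for example the D-homoannulation of 17-hydroxy-20-keto steroids. The six-membered ring arises by ring expansion, the former acetyl carbon being inserted between C1 and C5 of the cyclopentene, and not by an end-to-end cyclisation. The new stereocentre (C7 of the target) is controlled by the chelate, since C5 is delivered suprafacially to the acetyl face over which it already lies and keeps its own configuration, so the cis hydroxyl/OPMB pair of 13 becomes the cis C7-OH/C6-OPMB pair of 14. The step needs migration of C5 and not of the vinylic C2; the shift is reversible and 14, a conjugated enone without cyclopentene strain, should be the lowest-energy member of the equilibrating set, whereas the β,γ-enone from a C2 shift is not conjugated. Even a C2 shift followed by a methyl shift in the same chelate leads to the same constitution and the same configuration, so the outcome rests on the chelate geometry and not on the order of the shifts.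

Step 10
Reactants: 14 (5S,6S)-6-hydroxy-5-(PMB-oxy)-6-methylcyclohex-2-en-1-one
Product: 15 (5S,6S)-5,6-dihydroxy-6-methylcyclohex-2-en-1-one
Conditions: DDQ (1.2 equiv), CH2Cl2/pH 7 buffer (10:1), 0 °C → rt
Reagents that add atoms: none
Why: Oxidative PMB cleavage with DDQ in wet dichloromethane is placed here because the simple enone is inert to DDQ, whereas the final 1H-isochromene would be prone to hydride abstraction at C1.

Step 11
Reactants: 16 methyl orsellinate
Product: 17 methyl 2-hydroxy-6-methyl-4-(pivaloyloxy)benzoate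
Conditions: PivCl (1.05 equiv), Et3N, CH2Cl2, 0 °C
Reagents that add atoms: pivaloyl chloride, CC(C)(C)C(Cl)=O
Why: Acylation of a 2,4-dihydroxybenzoate goes to the 4-hydroxyl because the 2-hydroxyl is held in a hydrogen bond to the ester carbonyl.

Step 12
Reactants: 17 methyl 2-hydroxy-6-methyl-4-(pivaloyloxy)benzoate
Product: 18 methyl 2-methoxy-6-methyl-4-(pivaloyloxy)benzoate
Conditions: MeI, K2CO3, acetone, reflux
Reagents that add atoms: iodomethane, CI
Why: Williamson O-methylation of the remaining chelated phenol under anhydrous carbonate conditions should leave the hindered aryl pivalate and the methyl ester in place.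

Step 13
Reactants: 18 methyl 2-methoxy-6-methyl-4-(pivaloyloxy)benzoate
Product: 19 4-hydroxy-2-methoxy-6-methylbenzoic acid
Conditions: KOH (6 equiv), MeOH/H2O (3:1), reflux; then 1 M HCl, 0 °C, to pH 3
Reagents that add atoms: potassium hydroxide, [K+].[OH-]
Why: Saponification with excess hydroxide cleaves the aryl pivalate and the hindered methyl ester in one operation, and cold acidification avoids decarboxylation of the electron-rich acid.

Step 14
Reactants: 19 4-hydroxy-2-methoxy-6-methylbenzoic acid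
Product: 21 4-(TBS-oxy)-2-methoxy-6-methylbenzoic acid, via bis-silyl compound 20 (not isolated)
Conditions: TBSCl (2.5 equiv), imidazole, DMF, rt; then AcOH/THF/H2O (3:1:1), rt
Reagents that add atoms: tert-butyldimethylsilyl chloride, CC(C)(C)[Si](C)(C)Cl
Why: Silylation of both the phenol and the acid followed by mild aqueous acid, which hydrolyses the labile silyl ester but not the aryl silyl ether, is the standard way to a phenol-protected hydroxybenzoic acid.

Step 15
Reactants: 15 (5S,6S)-5,6-dihydroxy-6-methylcyclohex-2-en-1-one; 21 4-(TBS-oxy)-2-methoxy-6-methylbenzoic acid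
Product: 23 (1S,2S)-2-hydroxy-2-methyl-3-oxocyclohex-4-en-1-yl 4-(TBS-oxy)-2-methoxy-6-methylbenzoate, via acid chloride 22 (not isolated)
Conditions: 21, (COCl)2, DMF (cat.), CH2Cl2, 0 °C → rt, evaporate; then 15, Et3N, DMAP, CH2Cl2, 0 °C → rt
Reagents that add atoms: none
Why: The acid chloride acylates the secondary hydroxyl under DMAP catalysis (nucleophilic acyl substitution), while the tertiary α-ketol hydroxyl is too hindered to compete.

Step 16
Reactants: 23 (1S,2S)-2-hydroxy-2-methyl-3-oxocyclohex-4-en-1-yl 4-(TBS-oxy)-2-methoxy-6-methylbenzoate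
Product: 24 (1S,2S)-2-methyl-3-oxo-2-(TES-oxy)cyclohex-4-en-1-yl 4-(TBS-oxy)-2-methoxy-6-methylbenzoate
Conditions: TESOTf, 2,6-lutidine, CH2Cl2, −78 → 0 °C
Reagents that add atoms: triethylsilyl trifluoromethanesulfonate, CC[Si](CC)(CC)OS(=O)(=O)C(F)(F)F
Why: A silyl triflate with 2,6-lutidine is the standard method for silylating a hindered tertiary alcohol, which has to be masked before the organometallic step 18.

Step 17
Reactants: 25 (E)-crotonaldehyde
Product: 26 (3E)-1,1-dibromopenta-1,3-diene
Conditions: CBr4, PPh3, CH2Cl2, 0 °C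
Reagents that add atoms: carbon tetrabromide, BrC(Br)(Br)Br
Why: Corey–Fuchs dibromo-olefination of the enal gives the dibromodiene and leaves the E double bond of crotonaldehyde unchanged.

Step 18
Reactants: 24 (1S,2S)-2-methyl-3-oxo-2-(TES-oxy)cyclohex-4-en-1-yl 4-(TBS-oxy)-2-methoxy-6-methylbenzoate; 26 (3E)-1,1-dibromopenta-1,3-diene
Product: 29 (1S,2S)-2-methyl-5-[(E)-pent-3-en-1-yn-1-yl]-2-(TES-oxy)-3-(TMS-oxy)cyclohex-3-en-1-yl 4-(TBS-oxy)-2-methoxy-6-methylbenzoate (both C5 epimers), via lithium acetylide 27 (not isolated), via alkynylzinc bromide 28 (not isolated)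
Conditions: 26, n-BuLi (2.0 equiv), THF, −78 → 0 °C; ZnBr2, 0 °C; then 24, TMSOTf, −40 °C; Et3N quench; used crude
Reagents that add atoms: trimethylsilyl trifluoromethanesulfonate, C[Si](C)(C)OS(=O)(=O)C(F)(F)F
Why: Two equivalents of butyllithium convert the dibromodiene into the lithium acetylide (second stage of the Corey–Fuchs sequence), and after transmetalation the alkynylzinc adds 1,4 to the enone activated by the silyl triflate (silyl-triflate-promoted conjugate alkynylation) with trapping as the silyl enol ether, the new C4a centre being removed again in step 19.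

Step 19
Reactants: 29 silyl enol ether from step 18
Product: 30 (1S,2S)-2-methyl-3-oxo-5-[(E)-pent-3-en-1-yn-1-yl]-2-(TES-oxy)cyclohex-4-en-1-yl 4-(TBS-oxy)-2-methoxy-6-methylbenzoate
Conditions: Pd(OAc)2 (1.05 equiv), MeCN, rt
Reagents that add atoms: none
Why: Saegusa–Ito oxidation (palladium enolate formation and β-hydride elimination) regenerates the enone, and only the C4a hydrogen can be eliminated because the other α-carbon is quaternary.

Step 20
Reactants: 30 enynone from step 19
Product: 31 (1S,2S)-4-iodo-2-methyl-3-oxo-5-[(E)-pent-3-en-1-yn-1-yl]-2-(TES-oxy)cyclohex-4-en-1-yl 4-(TBS-oxy)-2-methoxy-6-methylbenzoate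
Conditions: I2 (3 equiv), DMAP (0.2 equiv), pyridine/CH2Cl2 (1:1), rt, dark
Reagents that add atoms: iodine, II
Why: α-Iodination of an enone with iodine and pyridine (amine conjugate addition, iodination of the enolate, elimination), here with DMAP as a more nucleophilic catalyst for the β-substituted enone, should place iodine at C8a without touching the silyl ethers or the ester.

Step 21
Reactants: 31 iodoenone from step 20; 32 (tributylstannyl)methanol
Product: 33 (1S,2S)-4-(hydroxymethyl)-2-methyl-3-oxo-5-[(E)-pent-3-en-1-yn-1-yl]-2-(TES-oxy)cyclohex-4-en-1-yl 4-(TBS-oxy)-2-methoxy-6-methylbenzoate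
Conditions: 32 (1.5 equiv), Pd2(dba)3 (5 mol %), AsPh3 (20 mol %), CuI (10 mol %), NMP, 50 °C
Reagents that add atoms: none
Why: Stille coupling of an α-iodoenone with (tributylstannyl)methanol is an established hydroxymethylation, and the Pd/AsPh3/CuI system is used because the vinyl iodide is tetrasubstituted.

Step 22
Reactants: 33 hydroxymethyl enynone from step 21
Product: 34 (6S,7S)-7-methyl-8-oxo-3-[(E)-prop-1-en-1-yl]-7-(TES-oxy)-5,6,7,8-tetrahydro-1H-isochromen-6-yl 4-(TBS-oxy)-2-methoxy-6-methylbenzoate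
Conditions: AgOTf (10 mol %), CH2Cl2, rt, dark
Reagents that add atoms: none
Why: Silver(I) activates the alkyne for intramolecular hydroalkoxylation as with o-alkynylbenzyl alcohols, and attack of the primary hydroxyl on the distal alkyne carbon (6-endo-dig) should prevail over 5-exo-dig because that carbon is the δ-terminus of the ynenone and carries the propenyl group that stabilises developing positive charge.

Step 23
Reactants: 34 protected bicycle from step 22
Product: 35 comazaphilone G, (6S,7S)-7-hydroxy-7-methyl-8-oxo-3-[(E)-prop-1-en-1-yl]-5,6,7,8-tetrahydro-1H-isochromen-6-yl 4-hydroxy-2-methoxy-6-methylbenzoate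
Conditions: TBAF/AcOH (1:1, 4 equiv), THF, 0 °C → rt
Reagents that add atoms: none
Why: Acetic-acid-buffered fluoride should remove the tertiary triethylsilyl ether and the aryl silyl ether in one operation while keeping the medium near neutral, so that the C6 aroyloxy group is not lost by vinylogous elimination.

**Compound list**

1 | (S)-glycidyl trityl ether | C1[C@H](O1)COC(c2ccccc2)(c3ccccc3)c4ccccc4 | starting material
2 | vinylmagnesium bromide | C=C[Mg]Br | starting material
3 | (2S)-1-(trityloxy)pent-4-en-2-ol | C=CC[C@H](O)COC(c1ccccc1)(c2ccccc2)c3ccccc3 | intermediate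
4 | (2S)-2-(PMB-oxy)-1-(trityloxy)pent-4-ene | C=CC[C@H](OCc1ccc(OC)cc1)COC(c2ccccc2)(c3ccccc3)c4ccccc4 | intermediate
5 | (2S)-2-(PMB-oxy)pent-4-en-1-ol | C=CC[C@H](OCc1ccc(OC)cc1)CO | intermediate
6 | (2S)-2-(PMB-oxy)pent-4-enal | C=CC[C@H](OCc1ccc(OC)cc1)C=O | intermediate
7 | (4S)-4-(PMB-oxy)hepta-1,6-dien-3-ol (both C3 epimers) | C=CC(O)[C@@H](OCc1ccc(OC)cc1)CC=C | intermediate
8 | (4S)-4-(PMB-oxy)hepta-1,6-dien-3-one | C=CC(=O)[C@@H](OCc1ccc(OC)cc1)CC=C | intermediate
9 | ethyl vinyl ether | C=COCC | starting material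
10 | 1-ethoxyvinyllithium | [Li]C(=C)OCC | intermediate
11 | (3R,4S)-3-ethenyl-2-ethoxy-4-(PMB-oxy)hepta-1,6-dien-3-ol | C=C(OCC)[C@@](O)(C=C)[C@@H](OCc1ccc(OC)cc1)CC=C | intermediate
12 | (3R,4S)-3-ethenyl-3-hydroxy-4-(PMB-oxy)hept-6-en-2-one | CC(=O)[C@@](O)(C=C)[C@@H](OCc1ccc(OC)cc1)CC=C | intermediate
13 | 1-[(1R,5S)-1-hydroxy-5-(PMB-oxy)cyclopent-2-en-1-yl]ethanone | CC(=O)[C@@]1(O)C=CC[C@@H]1OCc2ccc(OC)cc2 | intermediate
14 | (5S,6S)-6-hydroxy-5-(PMB-oxy)-6-methylcyclohex-2-en-1-one | C1=CC(=O)[C@@](C)(O)[C@@H](OCc2ccc(OC)cc2)C1 | intermediate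
15 | (5S,6S)-5,6-dihydroxy-6-methylcyclohex-2-en-1-one | C1=CC(=O)[C@@](C)(O)[C@@H](O)C1 | intermediate
16 | methyl orsellinate | COC(=O)c1c(C)cc(O)cc1O | starting material
17 | methyl 2-hydroxy-6-methyl-4-(pivaloyloxy)benzoate | COC(=O)c1c(C)cc(OC(=O)C(C)(C)C)cc1O | intermediate
18 | methyl 2-methoxy-6-methyl-4-(pivaloyloxy)benzoate | COC(=O)c1c(C)cc(OC(=O)C(C)(C)C)cc1OC | intermediate
19 | 4-hydroxy-2-methoxy-6-methylbenzoic acid | OC(=O)c1c(C)cc(O)cc1OC | intermediate
20 | tert-butyldimethylsilyl 4-(TBS-oxy)-2-methoxy-6-methylbenzoate | CC(C)(C)[Si](C)(C)OC(=O)c1c(C)cc(O[Si](C)(C)C(C)(C)C)cc1OC | intermediate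
21 | 4-(TBS-oxy)-2-methoxy-6-methylbenzoic acid | OC(=O)c1c(C)cc(O[Si](C)(C)C(C)(C)C)cc1OC | intermediate
22 | 4-(TBS-oxy)-2-methoxy-6-methylbenzoyl chloride | ClC(=O)c1c(C)cc(O[Si](C)(C)C(C)(C)C)cc1OC | intermediate
23 | (1S,2S)-2-hydroxy-2-methyl-3-oxocyclohex-4-en-1-yl 4-(TBS-oxy)-2-methoxy-6-methylbenzoate | C1=CC(=O)[C@@](C)(O)[C@@H](OC(=O)c2c(C)cc(O[Si](C)(C)C(C)(C)C)cc2OC)C1 | intermediate
24 | (1S,2S)-2-methyl-3-oxo-2-(TES-oxy)cyclohex-4-en-1-yl 4-(TBS-oxy)-2-methoxy-6-methylbenzoate | C1=CC(=O)[C@@](C)(O[Si](CC)(CC)CC)[C@@H](OC(=O)c2c(C)cc(O[Si](C)(C)C(C)(C)C)cc2OC)C1 | intermediate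
25 | (E)-crotonaldehyde | C/C=C/C=O | starting material
26 | (3E)-1,1-dibromopenta-1,3-diene | C/C=C/C=C(Br)Br | intermediate
27 | lithium (E)-pent-3-en-1-yn-1-ide | C/C=C/C#C[Li] | intermediate
28 | [(E)-pent-3-en-1-yn-1-yl]zinc bromide | C/C=C/C#C[Zn]Br | intermediate
29 | (1S,2S)-2-methyl-5-[(E)-pent-3-en-1-yn-1-yl]-2-(TES-oxy)-3-(TMS-oxy)cyclohex-3-en-1-yl 4-(TBS-oxy)-2-methoxy-6-methylbenzoate (both C5 epimers) | C1(C#C/C=C/C)C=C(O[Si](C)(C)C)[C@@](C)(O[Si](CC)(CC)CC)[C@@H](OC(=O)c2c(C)cc(O[Si](C)(C)C(C)(C)C)cc2OC)C1 | intermediate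
30 | (1S,2S)-2-methyl-3-oxo-5-[(E)-pent-3-en-1-yn-1-yl]-2-(TES-oxy)cyclohex-4-en-1-yl 4-(TBS-oxy)-2-methoxy-6-methylbenzoate | C1(C#C/C=C/C)=CC(=O)[C@@](C)(O[Si](CC)(CC)CC)[C@@H](OC(=O)c2c(C)cc(O[Si](C)(C)C(C)(C)C)cc2OC)C1 | intermediate
31 | (1S,2S)-4-iodo-2-methyl-3-oxo-5-[(E)-pent-3-en-1-yn-1-yl]-2-(TES-oxy)cyclohex-4-en-1-yl 4-(TBS-oxy)-2-methoxy-6-methylbenzoate | C1(C#C/C=C/C)=C(I)C(=O)[C@@](C)(O[Si](CC)(CC)CC)[C@@H](OC(=O)c2c(C)cc(O[Si](C)(C)C(C)(C)C)cc2OC)C1 | intermediate
32 | (tributylstannyl)methanol | CCCC[Sn](CCCC)(CCCC)CO | starting material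
33 | (1S,2S)-4-(hydroxymethyl)-2-methyl-3-oxo-5-[(E)-pent-3-en-1-yn-1-yl]-2-(TES-oxy)cyclohex-4-en-1-yl 4-(TBS-oxy)-2-methoxy-6-methylbenzoate | C1(C#C/C=C/C)=C(CO)C(=O)[C@@](C)(O[Si](CC)(CC)CC)[C@@H](OC(=O)c2c(C)cc(O[Si](C)(C)C(C)(C)C)cc2OC)C1 | intermediate
34 | (6S,7S)-7-methyl-8-oxo-3-[(E)-prop-1-en-1-yl]-7-(TES-oxy)-5,6,7,8-tetrahydro-1H-isochromen-6-yl 4-(TBS-oxy)-2-methoxy-6-methylbenzoate | C/C=C/C1=CC2=C(CO1)C(=O)[C@@](C)(O[Si](CC)(CC)CC)[C@@H](OC(=O)c3c(C)cc(O[Si](C)(C)C(C)(C)C)cc3OC)C2 | intermediate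
35 | comazaphilone G, (6S,7S)-7-hydroxy-7-methyl-8-oxo-3-[(E)-prop-1-en-1-yl]-5,6,7,8-tetrahydro-1H-isochromen-6-yl 4-hydroxy-2-methoxy-6-methylbenzoate | C/C=C/C1=CC2=C(CO1)C(=O)[C@@](C)(O)[C@@H](OC(=O)c3c(C)cc(O)cc3OC)C2 | target

**Step count**

Total: 23 steps. Longest linear sequence: 18 steps (steps 1–10, 15, 16, 18–23); the aryl acid (steps 11–14) and the dibromodiene (step 17) are side branches.

**Steps most likely to fail**

Step 9 (ring expansion). The vinylic ring carbon may migrate faster than C5 and the resulting β,γ-enone may not equilibrate onward, or p-methoxybenzyl alcohol may be lost from C6 by vinylogous elimination in the hot Lewis-acidic medium. The fallback sets out from aldehyde 6 and builds the same cyclohexenone by an aldol ring closure, with C7 set by a chelation-controlled methyl addition instead of a shift. Addition of 1-ethoxyvinyllithium 10 to 6 (THF, −78 °C) would give (4S)-2-ethoxy-4-(PMB-oxy)hepta-1,6-dien-3-ol F1, and Dess–Martin oxidation the α-ethoxy enone (4S)-2-ethoxy-4-(PMB-oxy)hepta-1,6-dien-3-one F2. Addition of MeMgBr (CH2Cl2/Et2O, −78 °C) under chelation by the PMB ether delivers methyl from the α-hydrogen face and should give (3S,4S)-2-ethoxy-3-methyl-4-(PMB-oxy)hepta-1,6-dien-3-ol F3, whose tertiary hydroxyl already has the C7 configuration. Dilute HCl hydrolyses the enol ether to (3S,4S)-3-hydroxy-3-methyl-4-(PMB-oxy)hept-6-en-2-one F4. Lemieux–Johnson cleavage of the terminal alkene (OsO4 cat., NaIO4, 2,6-lutidine, dioxane/H2O) gives (3S,4S)-4-hydroxy-4-methyl-5-oxo-3-(PMB-oxy)hexanal F5, and intramolecular aldol condensation of the methyl ketone onto the aldehyde (pyrrolidine/AcOH) closes the enone and comes back to the route at 14.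

Step 20 (α-iodination). Conjugate addition of the amine to the β-substituted, alkynyl-bearing enone may be slow, so that iodine adds to the enyne side chain or conversion stalls. The fallback sets out from 24 and installs the hydroxymethyl carbon before the alkyne. A Morita–Baylis–Hillman reaction of 24 with aqueous formaldehyde (DMAP, THF/H2O) should give (1S,2S)-4-(hydroxymethyl)-2-methyl-3-oxo-2-(TES-oxy)cyclohex-4-en-1-yl 4-(TBS-oxy)-2-methoxy-6-methylbenzoate F6. TMSCl/Et3N gives its primary trimethylsilyl ether F7. Conjugate alkynylation as in step 18 gives the TMS enol ether of the 5-pentenynyl adduct F8. Saegusa oxidation followed by a dilute citric acid wash, which removes the primary trimethylsilyl ether, comes back to the route at 33.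

Step 7 (acetyl anion addition). Chelation may be incomplete, giving poor facial selectivity at the acyclic ketone, or the vinyl ketone may polymerise in the presence of the magnesium salt. The fallback sets out from 8 and closes the five-membered ring first, so that the ring and not a chelate controls the addition. Ring-closing metathesis of 8 (Grubbs second-generation catalyst) gives (5S)-5-(PMB-oxy)cyclopent-2-en-1-one F9. Addition of 10 in the presence of CeCl3 (THF, −78 °C), anti to the adjacent PMB ether, gives (1R,5S)-1-(1-ethoxyethenyl)-5-(PMB-oxy)cyclopent-2-en-1-ol F10. Dilute HCl hydrolyses the enol ether and comes back to the route at 13.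

**Further compounds**

F1 | step 9 | (4S)-2-ethoxy-4-(PMB-oxy)hepta-1,6-dien-3-ol (both C3 epimers) | C=C(OCC)C(O)[C@@H](OCc1ccc(OC)cc1)CC=C
F2 | step 9 | (4S)-2-ethoxy-4-(PMB-oxy)hepta-1,6-dien-3-one | C=C(OCC)C(=O)[C@@H](OCc1ccc(OC)cc1)CC=C
F3 | step 9 | (3S,4S)-2-ethoxy-3-methyl-4-(PMB-oxy)hepta-1,6-dien-3-ol | C=C(OCC)[C@@](C)(O)[C@@H](OCc1ccc(OC)cc1)CC=C
F4 | step 9 | (3S,4S)-3-hydroxy-3-methyl-4-(PMB-oxy)hept-6-en-2-one | CC(=O)[C@@](C)(O)[C@@H](OCc1ccc(OC)cc1)CC=C
F5 | step 9 | (3S,4S)-4-hydroxy-4-methyl-5-oxo-3-(PMB-oxy)hexanal | CC(=O)[C@@](C)(O)[C@@H](OCc1ccc(OC)cc1)CC=O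
F6 | step 20 | (1S,2S)-4-(hydroxymethyl)-2-methyl-3-oxo-2-(TES-oxy)cyclohex-4-en-1-yl 4-(TBS-oxy)-2-methoxy-6-methylbenzoate | C1=C(CO)C(=O)[C@@](C)(O[Si](CC)(CC)CC)[C@@H](OC(=O)c2c(C)cc(O[Si](C)(C)C(C)(C)C)cc2OC)C1
F7 | step 20 | (1S,2S)-2-methyl-3-oxo-2-(TES-oxy)-4-[(TMS-oxy)methyl]cyclohex-4-en-1-yl 4-(TBS-oxy)-2-methoxy-6-methylbenzoate | C1=C(CO[Si](C)(C)C)C(=O)[C@@](C)(O[Si](CC)(CC)CC)[C@@H](OC(=O)c2c(C)cc(O[Si](C)(C)C(C)(C)C)cc2OC)C1
F8 | step 20 | (1S,2S)-2-methyl-5-[(E)-pent-3-en-1-yn-1-yl]-2-(TES-oxy)-3-(TMS-oxy)-4-[(TMS-oxy)methyl]cyclohex-3-en-1-yl 4-(TBS-oxy)-2-methoxy-6-methylbenzoate (both C5 epimers) | C1(C#C/C=C/C)C(CO[Si](C)(C)C)=C(O[Si](C)(C)C)[C@@](C)(O[Si](CC)(CC)CC)[C@@H](OC(=O)c2c(C)cc(O[Si](C)(C)C(C)(C)C)cc2OC)C1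
F9 | step 7 | (5S)-5-(PMB-oxy)cyclopent-2-en-1-one | O=C1C=CC[C@@H]1OCc2ccc(OC)cc2
F10 | step 7 | (1R,5S)-1-(1-ethoxyethenyl)-5-(PMB-oxy)cyclopent-2-en-1-ol | C=C(OCC)[C@@]1(O)C=CC[C@@H]1OCc2ccc(OC)cc2
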